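## Structural features

The target is a glycerol ether alkylated at O2 by an unbranched eight‑carbon chain whose far end is bonded to C1 of a C12 tetracycle. In the tetracycle, cyclohexane ring A (C1–C6) shares C4–C5 with cyclobutane ring B (C4, C5, C7, C12), ring B shares C7–C12 with ring C (C7, C8, C11, C12), and ring C shares C8–C11 with ring D (C8, C9, C10, C11). All three fusions are cis and neighbouring rings lie anti across each shared four‑membered ring, so the six contiguous methines C4, C5, C7, C8, C11 and C12 form a staircase; the seventh stereocentre, C1 (S), is insulated from them by C6 and by C2–C3 and holds the chain on the face of ring A that also carries ring B (H1, H4 and H5 are cis). Without the chain the tetracycle has a mirror plane through the midpoints of C1–C2, C4–C5, C7–C12, C8–C11 and C9–C10, so the absolute configuration rests only on the choice of C1 over C2; the glycerol carbon is not stereogenic. The fragile part is the ladder of bicyclo[2.2.0]hexane units, which should be kept away from strong Lewis or Brønsted acids, from prolonged heating and from cations or long‑lived radicals next to the four‑membered rings, whereas the 1,3‑diol is robust once protected. The real difficulty is threefold: three cis,anti‑fused cyclobutanes that end with no functional group, an enantiotopic‑carbon decision remote from every other stereocentre, and a chain that must sit on the more hindered face of ring A. Ring D alone has two adjacent methylene carbons (C9 and C10), so its C8–C9 and C10–C11 bonds can both be made by laying a two‑carbon ketene unit across a C8=C11 cyclobutene of a ring A/B/C tricycle, and the carbonyl and chlorines that such a unit brings can be erased afterwards.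

## Logic of the disconnections

32 to 30. The C1–H bond and the adjacent chain C–H bond are removed (returning an exocyclic C1=C bond) together with the two O–CH2Ph bonds. C1 is the only stereocentre not locked into the ladder; as an sp2 carbon it can receive its hydrogen last, from the open face. One stereocentre and both protecting groups vanish in one operation. The forward step must deliver hydrogen anti to ring B without cleaving strained C–C bonds.

30 to 23 and 29 (from 28). The exocyclic C1=C bond is cut. This divides the molecule into the ring system and the complete side chain, so the synthesis becomes convergent and the core needs nothing but a C1 carbonyl. The forward step is a carbonyl olefination with a basic ylide that must not be lost to enolisation; alkene geometry is irrelevant.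

28 to 27, then to 24 and 25. The C–P bond and the chain C–O ether bond are cut. Both pieces are commercial. The demand is mono‑substitution of a symmetrical dibromide.

23 to 22 to 20. C1=O is traced to C1–OH, then C1–O and C2–H are removed to leave C1=C2. 20 has a mirror plane, so the whole question of absolute configuration shrinks to one choice between two enantiotopic alkene carbons, and every earlier compound may be achiral or racemic. The forward step needs a chiral reagent that tells C1 from C2, and the facial diastereomer must be removed before oxidation.

20 to 17 to 16 to 15. The two C9–H bonds are exchanged for C9=O (through C=N) and the two C10–H bonds for C10–Cl. These groups are the marks of a haloketene cycloadduct and sit on the only two methylenes of ring D. Ring D thereby becomes a retron for a two‑bond cycloaddition. The forward steps must remove chlorine and oxygen under conditions mild enough for the ladder and for the ring A alkene.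

15 to 12 and 14 (14 from 13). C8–C9 and C10–C11 are cut. One ring, two C–C bonds and two stereocentres are removed at once; 12 is meso and either orientation of 14 is productive. The forward step must choose the strained C8=C11 alkene over C1=C2 and the exo face over the endo face.

12 to 11 to 10, then to 8 and 9. The C8=C11 π bond is traced to two carboxyl groups on C8 and C11, then C7–C8 and C11–C12 are cut. A cyclobutene is thereby recognised as a masked photoadduct of a cyclic anhydride, so ring C arrives already carrying its alkene and no anion has to be generated on a bicyclo[2.2.0]hexane. 8 is again meso, and the configuration at the carboxyl‑bearing carbons is irrelevant. The demands are addition at the strained alkene and on its exo face, and an oxidative decarboxylation that spares the ring A alkene.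

8 to 6 to 5, then to 1 and 3 (3 from 2). The C7=C12 π bond is traced to a carbonyl, then C4–C12 and C5–C7 are cut. This reaches two bulk chemicals, and the cationic two‑carbon unit gives the halogen‑free cyclobutanone in one operation from an unstrained alkene. The demands are mono‑addition to a symmetrical diene and alkene formation without skeletal rearrangement.

## Other disconnections considered

Alternative 1: The cut is C3–C4 and C5–C6: ring A is assembled on a four‑membered enone that becomes ring B, with C12 as a carbonyl. The forward key step is a Diels–Alder reaction of cyclobut‑2‑enone A1 with the chain‑bearing diene A2 under a chiral Lewis acid (an oxazaborolidine activated by AlBr3) to give bicyclic ketone A3.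
- In its favour: one catalytic step makes ring A, fixes C4 and C5 in the absolute sense, and brings the chain in with the expected para regiochemistry.
- Against it here: C1 is still sp2 in A3, so its configuration again depends on a later face‑selective hydrogenation. A3 is chiral, so each later four‑membered‑ring annulation gives regioisomeric or diastereomeric mixtures that must be carried along. The trisubstituted C1=C2 alkene is a better nucleophile than the disubstituted one of 12 and would compete harder for an electrophilic ketene. A1 is volatile and polymerisable and must be prepared.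
- Comparison: on absolute stereocontrol the alternative is the better plan (catalytic, early, no stoichiometric chiral borane). On the logic of rings C and D the two are equal, since both still need two cyclobutane annulations. On symmetry the chosen plan is better (only meso or racemic single compounds up to 20). On step count they are about equal: the alternative saves the desymmetrisation, oxidation and olefination but pays for the diene, the enone, silyl removal and the glyceryl ether.

Alternative 2: The cut is C4–C12: ring B arises by expansion of a cyclopropane fused at C4–C5. The forward key step is base‑induced decomposition (Bamford–Stevens) of tosylhydrazone A4 to a cyclopropylcarbene, in which a ring bond shifts to the carbene carbon to give cyclobutene A5.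
- In its favour: C1 is bought from the chiral pool and is already sp3, so no late hydrogenation has to find the right face. Ring A is saturated, so no second alkene competes in later annulations. Either migrating bond leads to the same product.
- Against it here: the cyclopropane must be placed on the same face as the side arm, against the steric bias. Cyclopropylcarbenes also fragment to alkene plus alkyne and undergo hydrogen shifts. Rings C and D are still missing and would be added to a chiral substrate (isomeric mixtures). The one‑carbon arm must be lengthened by seven carbons before etherification.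
- Comparison: the alternative is better on C1 control and on site selectivity. The chosen plan is better on symmetry and on the reliability of its ring‑forming steps, and is shorter by several steps.

Alternative 3: The cut is C4–C5: ring B is closed last onto a ring C/D bicycle. The forward key step is double deprotonation of diester A6 with LiN(iPr)2 and oxidation of the dienolate (I2 or CuBr2) to give cyclobutane diester A7.
- In its favour: the ladder is finished before ring A exists, so no alkene competes with a cyclobutene at any point. The ester α‑centres can be equilibrated. The two ester carbons are C3 and C6, from which ring A could be completed by reduction, two‑carbon extension of each arm and ring‑closing metathesis to reach 20, where it would join the chosen route.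
- Against it here: a strained four‑membered ring must be closed by a radical or oxidative coupling that competes with intermolecular coupling and α‑halogenation. The cis diester needed for ring A is the less stable arrangement. A6 itself needs a multi‑step synthesis.
- Comparison: on site selectivity the alternative is the better plan. From 20 onwards the two are equal, since the same desymmetrisation is needed. On the strain‑building step and on step count the chosen plan is better, because a ketene cycloaddition forms two bonds in an allowed pericyclic event whereas the coupling forms one bond against the full strain of the ring.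

Key step: step 7

Remark on the chemistry: 12 and 14 are achiral, so 15 can only form as a racemate. It and every other chiral compound before 20 (4–7 and 16–19) are drawn as one enantiomer of a racemate, which is harmless because both enantiomers give meso 8 or meso 20; 10, 11 and 12 are meso.

Assumption: (+)-Ipc2BH is taken to show with 20 the sense of induction it shows with simple cis‑1,2‑disubstituted alkenes, which places boron on C1; the antipodal reagent from (+)-α‑pinene would be used if the sense proved to be reversed.

Locants C1–C12 of the target are used in the reasoning for all bicyclic, tricyclic and tetracyclic compounds; systematic names carry their own locants.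

## Route

Step 1
Reactants: 1 cyclohexa-1,4-diene; 2 N,N-dimethylacetamide
Product: 5 (±)-cis-bicyclo[4.2.0]oct-3-en-7-one, via keteniminium triflate 3 (not isolated), via cyclobutaniminium triflate 4 (not isolated)
Conditions: Tf2O (1.2 equiv), 2,4,6-collidine (1.2 equiv, added slowly), 1 (4 equiv), ClCH2CH2Cl, −20 → 80 °C; then H2O, 60 °C
Reagents that add atoms: water, O
Why: Keteniminium–alkene [2+2] cycloaddition: Tf2O activates the amide and collidine removes an α‑proton to give keteniminium ion 3, which does not dimerise and adds to one alkene of 1 (used in excess so the second alkene is not engaged), suprafacially on the cis alkene, so the ring fusion is cis. Hydrolysis of iminium salt 4 in the same flask gives the halogen‑free cyclobutanone directly.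

Step 2
Reactants: 5 (±)-cis-bicyclo[4.2.0]oct-3-en-7-one
Product: 6 (±)-cis-bicyclo[4.2.0]oct-3-en-7-one p-toluenesulfonylhydrazone
Conditions: TsNHNH2, MeOH, 20 °C
Reagents that add atoms: p-toluenesulfonyl hydrazide, Cc1ccc(cc1)S(=O)(=O)NN
Why: Hydrazone formation by condensation with the unhindered, strained ketone; the product should crystallise from the alcohol and is dried before the next step.

Step 3
Reactants: 6 (±)-cis-bicyclo[4.2.0]oct-3-en-7-one p-toluenesulfonylhydrazone
Product: 8 cis-bicyclo[4.2.0]octa-3,7-diene (meso), via vinyllithium 7 (not isolated)
Conditions: n-BuLi (2.3 equiv), TMEDA, Et2O, −78 → 20 °C; then H2O, 0 °C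
Reagents that add atoms: none
Why: Shapiro reaction: N–H and then α‑C–H deprotonation at the less substituted methylene, loss of sulfinate and N2 to vinyllithium 7, and protonation by water. No carbene or cation is involved, so the four‑membered ring does not rearrange and the cis fusion is untouched.

Step 4
Reactants: 8 cis-bicyclo[4.2.0]octa-3,7-diene; 9 maleic anhydride
Product: 10 cis,anti,cis-tricyclo[6.2.0.0^2,7]dec-4-ene-9,10-dicarboxylic anhydride (meso; ring C fused on the exo face of ring B, anti to ring A; anhydride ring drawn anti to ring B)
Conditions: acetophenone (sensitiser), hν (Pyrex, 350 nm), EtOAc, 0–10 °C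
Reagents that add atoms: none
Why: Triplet‑sensitised [2+2] photocycloaddition of maleic anhydride to an alkene through a 1,4‑biradical; the cyclobutene should react before the cyclohexene because its strain is released as its carbons pyramidalise, and attack on its convex face, anti to ring A, sets C7 and C12 cis to each other and ring C anti to ring A. The configuration at the two anhydride‑bearing carbons (C8, C11) is of no consequence, since both become sp2 in step 6.

Step 5
Reactants: 10 cis,anti,cis-tricyclo[6.2.0.0^2,7]dec-4-ene-9,10-dicarboxylic anhydride
Product: 11 cis,anti,cis-tricyclo[6.2.0.0^2,7]dec-4-ene-9,10-dicarboxylic acid (meso; carboxyl groups cis)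
Conditions: THF–H2O (3:1), 50 °C
Reagents that add atoms: water, O
Why: Hydrolysis of the cyclic anhydride by nucleophilic acyl substitution under neutral conditions; no stereocentre is touched, and the free diacid is the form that exchanges onto lead in the next step.

Step 6
Reactants: 11 cis,anti,cis-tricyclo[6.2.0.0^2,7]dec-4-ene-9,10-dicarboxylic acid
Product: 12 cis,anti,cis-tricyclo[6.2.0.0^2,7]deca-4,9-diene (meso; alkenes C1=C2 and C8=C11; rings A and B with the ring C cyclobutene)
Conditions: Pb(OAc)4 (1.5 equiv), pyridine, 50–55 °C; pentane extraction, cold aqueous wash
Reagents that add atoms: none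
Why: Oxidative bis‑decarboxylation of a vicinal diacid with lead tetraacetate: ligand exchange gives a lead dicarboxylate that loses two CO2 and Pb(OAc)2 to leave the C8=C11 alkene, the classical way of unveiling a bicyclo[2.2.0]hexene. The ring‑fusion centres C7 and C12 are not involved, and the pyridine medium keeps acid away from the strained alkene.

Step 7
Reactants: 12 cis,anti,cis-tricyclo[6.2.0.0^2,7]deca-4,9-diene; 13 trichloroacetyl chloride
Product: 15 (±)-5,5-dichlorotetracyclo[6.4.0.0^2,7.0^3,6]dodec-10-en-4-one (ring D dichlorocyclobutanone: C9 carbonyl and C10 dichloride; all fusions cis and neighbouring rings anti), via dichloroketene 14 (not isolated)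
Conditions: Zn–Cu couple, Et2O–DME (9:1), 13 (1.2 equiv) added over several hours, 20–30 °C; filtration, NaHCO3 wash, short neutral alumina plug
Reagents that add atoms: none
Why: Zinc removes two chlorines from 13 to release 14, which adds across C8=C11 of 12 in a thermal ketene–alkene [2+2] cycloaddition; the closest known reactions are the zinc‑mediated dichloroketene annulations of cyclopentene, norbornene and simple cyclobutenes. The addition is concerted but asynchronous ([π2s+π2a]): the electrophilic central carbon of 14 bonds first to one alkene carbon in an orthogonal approach and the CCl2 terminus closes on the other, suprafacially on the alkene, so H8 and H11 stay cis and ring D is cis‑fused. Ring D is thus closed by an intermolecular two‑bond annulation (C8–C9 and C10–C11 in one event) and not by cyclisation of a chain. The new stereocentres C8 and C11 are set relative to C7 and C12 by approach to the exo face of the bicyclo[2.2.0]hexene, because the endo face is covered by the C4–H and C5–H bonds of ring B; ring D therefore forms anti to ring B. Site selectivity over the C1=C2 alkene is needed and should come from strain: the cyclobutene sheds part of its olefinic strain as its carbons pyramidalise, whereas a cyclohexene is among the poorest partners of 14, and slow addition of a small excess of 13 keeps 14 scarce. Orientation needs no control, since either sense gives the same racemate and both enantiomers converge on meso 20 once C9 and C10 are methylenes. DME binds ZnCl2 so that neither the strained alkene nor the product meets a soluble Lewis acid.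

Step 8
Reactants: 15 (±)-5,5-dichlorotetracyclo[6.4.0.0^2,7.0^3,6]dodec-10-en-4-one
Product: 16 (±)-tetracyclo[6.4.0.0^2,7.0^3,6]dodec-10-en-4-one (C9 ketone)
Conditions: Zn dust, AcOH, 20 °C
Reagents that add atoms: none
Why: Reductive dechlorination of the α,α‑dichlorocyclobutanone through its zinc enolate, at room temperature to spare the ladder. The ring‑fusion centre C8 next to the carbonyl stays cis because a trans‑fused bicyclo[2.2.0]hexane is not accessible.

Step 9
Reactants: 16 (±)-tetracyclo[6.4.0.0^2,7.0^3,6]dodec-10-en-4-one
Product: 17 p-toluenesulfonylhydrazone of 16
Conditions: TsNHNH2, MeOH, 20 °C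
Reagents that add atoms: p-toluenesulfonyl hydrazide, Cc1ccc(cc1)S(=O)(=O)NN
Why: Hydrazone formation under neutral conditions; the isolated ring A alkene is inert and the imine geometry is irrelevant.

Step 10
Reactants: 17 p-toluenesulfonylhydrazone of 16
Product: 20 meso tetracyclo[6.4.0.0^2,7.0^3,6]dodec-10-ene (cis,anti,cis,anti,cis; C1=C2 alkene), via borylhydrazine 18 (not isolated), via diazene 19 (not isolated)
Conditions: catecholborane (1.2 equiv), CHCl3, 0 → 20 °C; then NaOAc·3H2O, 60 °C
Reagents that add atoms: none
Why: Caglioti‑type reduction of the tosylhydrazone in its catecholborane form: hydride adds to C9 of the C=N bond (18), acetate triggers loss of sulfinate to diazene 19, and 19 loses N2 with transfer of hydrogen to carbon, leaving a C9 methylene. The conditions are neither strongly basic nor hot, so the ring A alkene should not migrate and the ladder should survive; the product regains the mirror plane.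

Step 11
Reactants: 20 meso tetracyclo[6.4.0.0^2,7.0^3,6]dodec-10-ene
Product: 22 (1R)-cis,anti,cis,anti,cis-tetracyclo[6.4.0.0^2,7.0^3,6]dodecan-10-ol (hydroxyl on C1 and on the face of ring A away from ring B), via trialkylborane 21 (not isolated)
Conditions: (+)-Ipc2BH [from (−)-α-pinene and BH3·SMe2, THF, 0 °C], THF, −25 → 0 °C; then NaOH, H2O2, 0 → 25 °C; chromatography
Reagents that add atoms: hydrogen peroxide, OO
Why: Asymmetric hydroboration of a cis‑disubstituted alkene with diisopinocampheylborane, then oxidation with retention: H and B add syn from the convex face of ring A (anti to ring B), and the chiral borane chooses between the enantiotopic carbons C1 and C2, so boron and then oxygen end on C1. The minor carbinol formed on the ring B face is a diastereomer and is removed by chromatography, because on oxidation it would give the enantiomer of 23.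

Step 12
Reactants: 22 (1R)-cis,anti,cis,anti,cis-tetracyclo[6.4.0.0^2,7.0^3,6]dodecan-10-ol
Product: 23 cis,anti,cis,anti,cis-tetracyclo[6.4.0.0^2,7.0^3,6]dodecan-10-one (carbonyl on C1; single enantiomer)
Conditions: Dess–Martin periodinane, NaHCO3, CH2Cl2, 0 → 20 °C
Reagents that add atoms: none
Why: Dess–Martin oxidation of the secondary alcohol under bicarbonate buffering; the ketone is a single enantiomer only because the carbonyl sits on C1 and not on C2. No stereocentre is α to the carbonyl, so nothing can epimerise.

Step 13
Reactants: 24 1,3-bis(benzyloxy)propan-2-ol; 25 1,8-dibromooctane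
Product: 27 2-O-(8-bromooctyl)-1,3-di-O-benzylglycerol, via alkoxide 26 (not isolated)
Conditions: NaH, THF, 0 °C; then 25 (3 equiv), Bu4NI (cat.), 60 °C
Reagents that add atoms: none
Why: Williamson ether synthesis: the secondary alkoxide 26 displaces one primary bromide of 25 (SN2), the excess of dibromide suppressing the bis‑ether; iodide catalysis speeds the displacement.

Step 14
Reactants: 27 2-O-(8-bromooctyl)-1,3-di-O-benzylglycerol
Product: 28 {8-[1,3-bis(benzyloxy)propan-2-yloxy]octyl}triphenylphosphonium bromide
Conditions: PPh3, MeCN, 80 °C
Reagents that add atoms: triphenylphosphine, c1ccc(cc1)P(c1ccccc1)c1ccccc1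
Why: SN2 quaternisation of triphenylphosphine by the primary bromide; the ether and benzyl groups are inert.

Step 15
Reactants: 28 {8-[1,3-bis(benzyloxy)propan-2-yloxy]octyl}triphenylphosphonium bromide; 23 cis,anti,cis,anti,cis-tetracyclo[6.4.0.0^2,7.0^3,6]dodecan-10-one
Product: 30 exocyclic C1 alkylidene of the tetracycle carrying the dibenzyl glyceryl ether chain (E/Z mixture), via ylide 29 (not isolated)
Conditions: KN(SiMe3)2, THF, 0 °C; then 23, 0 → 40 °C
Reagents that add atoms: none
Why: Wittig olefination: the non‑stabilised ylide 29 adds to the unhindered cyclohexanone and the oxaphosphetane collapses to the trisubstituted exocyclic alkene and Ph3P=O. Both alkene geometries are acceptable because the alkene is hydrogenated next.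

Step 16
Reactants: 30 exocyclic C1 alkylidene of the tetracycle carrying the dibenzyl glyceryl ether chain
Product: 32 2-O-{8-[cis,anti,cis,anti,cis-tetracyclo[6.4.0.0^2,7.0^3,6]dodecan-10-yl]octyl}glycerol (C1 S; chain cis to ring B; CNP0193334.1), via dibenzyl ether 31 (not isolated)
Conditions: H2 (1 atm), Pd/C, EtOAc–EtOH, 20 °C
Reagents that add atoms: none
Why: Heterogeneous hydrogenation of the exocyclic alkene, followed in the same flask by hydrogenolysis of both benzyl ethers. The catalyst surface should meet the convex face of ring A, because the other face is screened by ring B and by the endo C7–H and C12–H bonds; hydrogen therefore reaches C1 anti to ring B and the chain ends cis to ring B. Unactivated cyclobutane C–C bonds are not expected to be cleaved at room temperature and 1 atm.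

## Compound list

1 | cyclohexa-1,4-diene | C1=CCC=CC1 | starting material
2 | N,N-dimethylacetamide | CC(=O)N(C)C | starting material
3 | N,N-dimethylketeniminium trifluoromethanesulfonate (formed in situ) | C=C=[N+](C)C.[O-]S(=O)(=O)C(F)(F)F | intermediate
4 | (±)-cis-N,N-dimethylbicyclo[4.2.0]oct-3-en-7-iminium trifluoromethanesulfonate (formed in situ) | C[N+](C)=C1C[C@H]2CC=CC[C@@H]12.[O-]S(=O)(=O)C(F)(F)F | intermediate
5 | (±)-cis-bicyclo[4.2.0]oct-3-en-7-one | O=C1C[C@H]2CC=CC[C@@H]12 | intermediate
6 | (±)-cis-bicyclo[4.2.0]oct-3-en-7-one p-toluenesulfonylhydrazone | Cc1ccc(cc1)S(=O)(=O)NN=C1C[C@H]2CC=CC[C@@H]12 | intermediate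
7 | 7-lithio-cis-bicyclo[4.2.0]octa-3,7-diene (formed in situ) | [Li]C1=C[C@H]2CC=CC[C@@H]12 | intermediate
8 | cis-bicyclo[4.2.0]octa-3,7-diene (meso) | C1=C[C@H]2CC=CC[C@@H]12 | intermediate
9 | maleic anhydride | O=C1OC(=O)C=C1 | starting material
10 | cis,anti,cis-tricyclo[6.2.0.0^2,7]dec-4-ene-9,10-dicarboxylic anhydride (meso; exo adduct, anhydride anti to ring B) | C1=CC[C@@H]2[C@H](C1)[C@H]1[C@@H]3C(=O)OC(=O)[C@@H]3[C@@H]21 | intermediate
11 | cis,anti,cis-tricyclo[6.2.0.0^2,7]dec-4-ene-9,10-dicarboxylic acid (meso; cis diacid) | C1=CC[C@@H]2[C@H](C1)[C@H]1[C@H](C(=O)O)[C@H](C(=O)O)[C@@H]21 | intermediate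
12 | cis,anti,cis-tricyclo[6.2.0.0^2,7]deca-4,9-diene (meso; rings A and B with the ring C cyclobutene) | C1=CC[C@@H]2[C@H](C1)[C@H]1C=C[C@@H]21 | intermediate
13 | trichloroacetyl chloride | ClC(=O)C(Cl)(Cl)Cl | starting material
14 | dichloroketene (formed in situ) | ClC(Cl)=C=O | intermediate
15 | (±)-5,5-dichlorotetracyclo[6.4.0.0^2,7.0^3,6]dodec-10-en-4-one (ring D dichlorocyclobutanone) | C1=CC[C@@H]2[C@H](C1)[C@H]1[C@@H]3C(=O)C(Cl)(Cl)[C@@H]3[C@@H]21 | intermediate
16 | (±)-tetracyclo[6.4.0.0^2,7.0^3,6]dodec-10-en-4-one | C1=CC[C@@H]2[C@H](C1)[C@H]1[C@@H]3C(=O)C[C@@H]3[C@@H]21 | intermediate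
17 | p-toluenesulfonylhydrazone of 16 | C1=CC[C@@H]2[C@H](C1)[C@H]1[C@@H]3C(=NNS(=O)(=O)c4ccc(C)cc4)C[C@@H]3[C@@H]21 | intermediate
18 | N-(1,3,2-benzodioxaborol-2-yl)-N'-tosylhydrazine at C9 (C9 configuration immaterial; formed in situ) | C1=CC[C@@H]2[C@H](C1)[C@H]1[C@@H]3C(N(NS(=O)(=O)c4ccc(C)cc4)B4Oc5ccccc5O4)C[C@@H]3[C@@H]21 | intermediate
19 | C9 monoalkyl diazene (C9 configuration immaterial; formed in situ) | C1=CC[C@@H]2[C@H](C1)[C@H]1[C@@H]3C(N=N)C[C@@H]3[C@@H]21 | intermediate
20 | meso cis,anti,cis,anti,cis-tetracyclo[6.4.0.0^2,7.0^3,6]dodec-10-ene | C1=CC[C@@H]2[C@H](C1)[C@H]1[C@@H]3CC[C@@H]3[C@@H]21 | intermediate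
21 | C1-(diisopinocampheylboryl) tetracycle, boron anti to ring B (formed in situ) | B([C@H]1C[C@H]2C[C@@H]([C@@H]1C)C2(C)C)([C@H]1C[C@H]2C[C@@H]([C@@H]1C)C2(C)C)[C@@H]1CC[C@@H]2[C@H](C1)[C@H]1[C@@H]3CC[C@@H]3[C@@H]21 | intermediate
22 | (1R) C1 alcohol of the tetracycle, hydroxyl anti to ring B | O[C@@H]1CC[C@@H]2[C@H](C1)[C@H]1[C@@H]3CC[C@@H]3[C@@H]21 | intermediate
23 | C1 ketone of the tetracycle (single enantiomer) | O=C1CC[C@@H]2[C@H](C1)[C@H]1[C@@H]3CC[C@@H]3[C@@H]21 | intermediate
24 | 1,3-bis(benzyloxy)propan-2-ol | OC(COCc1ccccc1)COCc1ccccc1 | starting material
25 | 1,8-dibromooctane | BrCCCCCCCCBr | starting material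
26 | sodium 1,3-bis(benzyloxy)propan-2-olate (formed in situ) | [Na+].[O-]C(COCc1ccccc1)COCc1ccccc1 | intermediate
27 | 2-O-(8-bromooctyl)-1,3-di-O-benzylglycerol | BrCCCCCCCCOC(COCc1ccccc1)COCc1ccccc1 | intermediate
28 | {8-[1,3-bis(benzyloxy)propan-2-yloxy]octyl}triphenylphosphonium bromide | [Br-].c1ccccc1[P+](c1ccccc1)(c1ccccc1)CCCCCCCCOC(COCc1ccccc1)COCc1ccccc1 | intermediate
29 | corresponding phosphonium ylide (formed in situ) | c1ccccc1P(c1ccccc1)(c1ccccc1)=CCCCCCCCOC(COCc1ccccc1)COCc1ccccc1 | intermediate
30 | C1 alkylidene tetracycle with dibenzyl glyceryl ether chain (E/Z mixture) | O(CCCCCCCC=C1CC[C@@H]2[C@H](C1)[C@H]1[C@@H]3CC[C@@H]3[C@@H]21)C(COCc1ccccc1)COCc1ccccc1 | intermediate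
31 | 1,3-di-O-benzyl ether of the target (C1 S; formed in situ) | O(CCCCCCCC[C@H]1CC[C@@H]2[C@H](C1)[C@H]1[C@@H]3CC[C@@H]3[C@@H]21)C(COCc1ccccc1)COCc1ccccc1 | intermediate
32 | 2-O-{8-[cis,anti,cis,anti,cis-tetracyclo[6.4.0.0^2,7.0^3,6]dodecan-10-yl]octyl}glycerol, C1 (S), chain cis to ring B | OCC(CO)OCCCCCCCC[C@H]1CC[C@@H]2[C@H](C1)[C@H]1[C@@H]3CC[C@@H]3[C@@H]21 | target

## Step count and risk

Total step count: 16. Longest linear sequence: 14 (steps 1–12, 15 and 16); steps 13 and 14 form the side branch.

Least certain steps:

Step 7 (key step). The most likely failure is erosion of site selectivity as conversion is pushed (capture of the ketene by the C1=C2 alkene, or double addition), together with acid‑induced cleavage or oligomerisation of the bicyclo[2.2.0]hexene before it is trapped, since this alkene is both the most reactive and the most acid‑labile in the route. The fallback sets out from 12 and comes back at 20, building ring D without any Lewis acid. Sensitised [2+2] photocycloaddition of 9 to the ring C alkene (acetophenone, light above 300 nm) should give the exo anhydride F1. Aqueous hydrolysis gives the cis diacid F2. Oxidative bis‑decarboxylation (Pb(OAc)4 in pyridine) gives the ring D cyclobutene F3. Diimide (potassium azodicarboxylate, AcOH, MeOH, 0 °C) then reduces only this strained alkene and leaves C1=C2, giving 20 and bypassing 15–17.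

Step 1. The likely failure is hydride transfer from the doubly allylic methylenes of 1 to the keteniminium ion or to the cationic intermediate of the stepwise addition (ending in aromatisation), together with self‑condensation of the unsubstituted keteniminium ion, both of which would starve a sluggish cyclohexene‑type alkene. The fallback sets out from 1 and comes back at 5, using a neutral ketene in place of the cation. Dichloroketene 14, generated from 13 and Zn–Cu as in step 7, adds to an excess of 1 to give the dichloroketone F4, and zinc in acetic acid removes both chlorines to give 5.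

Step 4. The likely failure is insufficient site selectivity of the triplet biradical addition (attack on the ring A alkene or hydrogen abstraction from its allylic positions) and incomplete exo selectivity. The fallback sets out from 8 and comes back at 12 by a thermal, strain‑selective annulation. Dichloroketene 14 (from 13 and Zn–Cu) adds to the cyclobutene of 8 on its convex face to give the dichloroketone F5; zinc in acetic acid gives the ketone F6; TsNHNH2 gives the tosylhydrazone F7; n‑BuLi and TMEDA convert it into the vinyllithium F8, and water gives 12.

Step 6. The likely failure is low conversion in the fragmentation of the lead dicarboxylate, with competing acetoxylation or lactonisation at the ring A alkene and loss of the volatile, acid‑sensitive diene on isolation. The fallback sets out from 8 and comes back at 12, replacing the oxidative decarboxylation by a reductive olefination. Acetone‑sensitised [2+2] photocycloaddition of vinylene carbonate to the cyclobutene of 8 should give the exo cyclic carbonate F9. Methanolysis (K2CO3, MeOH) gives the cis diol F10. Thiocarbonyldiimidazole gives the thionocarbonate F11, and Corey–Winter olefination with 1,3‑dimethyl‑2‑phenyl‑1,3,2‑diazaphospholidine at 40 °C gives 12.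

Step 11. The likely failure is poor discrimination of the enantiotopic alkene carbons, because the hindered borane reacts slowly with a cyclohexene and may shed α‑pinene to less selective boranes, combined with only modest facial bias. The fallback sets out from 20 and comes back at 22. Epoxidation on the convex face (mCPBA, NaHCO3, CH2Cl2) gives the meso epoxide F12. Enantioselective β‑elimination with a chiral lithium amide (LiN[CH(CH3)Ph]2, the enantiomer that removes the C3 proton) gives the allylic alcohol F13 with the hydroxyl on C1. Saturation of its alkene (diimide, or H2 over Pd/C) gives 22.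

Step 16. The likely failure is insufficient facial selectivity (hydrogen entering from the ring B face gives the C1 epimer, which would be hard to separate), with double‑bond migration on palladium and slow hydrogenolysis of strained bonds on long exposure as secondary risks. The fallback sets out from 22 and comes back at 31, using the fact that the carbinol configuration of 22 is exactly opposite to that needed for the chain. Tosylation (TsCl, pyridine) gives the tosylate F14. The Grignard reagent F15 is made from 27 and magnesium in THF. Copper‑catalysed coupling (CuI, that is copper iodide, with TMEDA and LiOMe, THF, 0 °C) displaces the tosylate by SN2 with inversion at C1, placing the chain on the ring B face and giving 31, which is isolated and debenzylated (H2, Pd/C) to 32.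

## Further compounds

F1 | step 7 | exo maleic anhydride photoadduct of 12 (anhydride on C9/C10, anti to ring C) | C1=CC[C@@H]2[C@H](C1)[C@H]1[C@@H]3[C@H]4C(=O)OC(=O)[C@H]4[C@@H]3[C@@H]21
F2 | step 7 | cis-C9,C10-dicarboxylic acid from F1 | C1=CC[C@@H]2[C@H](C1)[C@H]1[C@@H]3[C@@H](C(=O)O)[C@@H](C(=O)O)[C@@H]3[C@@H]21
F3 | step 7 | meso tetracyclic diene with C1=C2 and C9=C10 alkenes | C1=CC[C@@H]2[C@H](C1)[C@H]1[C@@H]3C=C[C@@H]3[C@@H]21
F4 | step 1 | (±)-cis-8,8-dichlorobicyclo[4.2.0]oct-3-en-7-one | O=C1C(Cl)(Cl)[C@H]2CC=CC[C@@H]12
F5 | step 4 | (±)-10,10-dichloro-cis,anti,cis-tricyclo[6.2.0.0^2,7]dec-4-en-9-one | C1=CC[C@@H]2[C@H](C1)[C@H]1C(=O)C(Cl)(Cl)[C@@H]21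
F6 | step 4 | (±)-cis,anti,cis-tricyclo[6.2.0.0^2,7]dec-4-en-9-one | C1=CC[C@@H]2[C@H](C1)[C@H]1C(=O)C[C@@H]21
F7 | step 4 | p-toluenesulfonylhydrazone of F6 | C1=CC[C@@H]2[C@H](C1)[C@H]1C(=NNS(=O)(=O)c3ccc(C)cc3)C[C@@H]21
F8 | step 4 | 9-lithio-cis,anti,cis-tricyclo[6.2.0.0^2,7]deca-4,9-diene | C1=CC[C@@H]2[C@H](C1)[C@H]1C([Li])=C[C@@H]21
F9 | step 6 | exo cyclic carbonate of cis,anti,cis-tricyclo[6.2.0.0^2,7]dec-4-ene-9,10-diol (carbonate anti to ring B) | C1=CC[C@@H]2[C@H](C1)[C@H]1[C@@H]3OC(=O)O[C@@H]3[C@@H]21
F10 | step 6 | cis,anti,cis-tricyclo[6.2.0.0^2,7]dec-4-ene-9,10-diol (cis diol) | C1=CC[C@@H]2[C@H](C1)[C@H]1[C@H](O)[C@H](O)[C@@H]21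
F11 | step 6 | cyclic thionocarbonate of F10 | C1=CC[C@@H]2[C@H](C1)[C@H]1[C@@H]3OC(=S)O[C@@H]3[C@@H]21
F12 | step 11 | meso C1,C2-epoxide of 20, oxygen anti to ring B | [C@H]14O[C@@H]4C[C@@H]2[C@H](C1)[C@H]1[C@@H]3CC[C@@H]3[C@@H]21
F13 | step 11 | allylic alcohol, hydroxyl on C1 anti to ring B, alkene C2=C3 | O[C@@H]1C=C[C@@H]2[C@H](C1)[C@H]1[C@@H]3CC[C@@H]3[C@@H]21
F14 | step 16 | p-toluenesulfonate of 22 | Cc1ccc(cc1)S(=O)(=O)O[C@@H]1CC[C@@H]2[C@H](C1)[C@H]1[C@@H]3CC[C@@H]3[C@@H]21
F15 | step 16 | Grignard reagent from 27 | Br[Mg]CCCCCCCCOC(COCc1ccccc1)COCc1ccccc1
A1 | alternative 1 | cyclobut-2-enone | O=C1CC=C1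
A2 | alternative 1 | 2-[8-(tert-butyldimethylsilyloxy)octyl]buta-1,3-diene | C=CC(=C)CCCCCCCCO[Si](C)(C)C(C)(C)C
A3 | alternative 1 | chain-bearing cis-bicyclo[4.2.0]oct-3-en-7-one (C12 ketone) | CC(C)(C)[Si](C)(C)OCCCCCCCCC1=CC[C@@H]2[C@H](C1)CC2=O
A4 | alternative 2 | exo-7-formyl-cis-bicyclo[4.1.0]heptane tosylhydrazone with a cis 3-(silyloxymethyl) group | CC(C)(C)[Si](C)(C)OC[C@H]1CC[C@@H]2[C@H](C1)[C@H]2C=NNS(=O)(=O)c1ccc(C)cc1
A5 | alternative 2 | all-cis 3-(tert-butyldimethylsilyloxymethyl)bicyclo[4.2.0]oct-7-ene | CC(C)(C)[Si](C)(C)OC[C@H]1CC[C@@H]2[C@H](C1)C=C2
A6 | alternative 3 | dimethyl cis-exo-bicyclo[2.2.0]hexane-2,3-diyldiacetate | COC(=O)C[C@H]1[C@@H]2CC[C@@H]2[C@H]1CC(=O)OC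
A7 | alternative 3 | dimethyl cis-exo [3]-ladderane-3,4-dicarboxylate | COC(=O)[C@@H]1[C@H](C(=O)OC)[C@H]2[C@@H]3CC[C@@H]3[C@@H]12
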